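Amounts first: in both earlier runs, product and starting material add up to less than the charge, so you should ask where the remainder sits and when it stops turning into product.

| setting | Tuesday's | Friday's | alpha | gamma | theta | eta | delta |
|---|---|---|---|---|---|---|---|
| starting material | 0.0068 M | 0.17 M | 0.15 M | 0.080 M | 0.20 M | 0.050 M | 0.012 M |
| gas | 16 mM (held) | 16 mM (held) | 16 mM (held) | 16 mM (held) | 16 mM (held) | 16 mM (held) | 16 mM (held) |
| remark | run made earlier | run made earlier |  |  |  |  |  |
| time |  |  | 30 h | 30 h | 30 h | 30 h | 30 h |

| run | time / h | product / % | starting material / % |
|---|---|---|---|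
| Tuesday's | 1.33 | 0 | 90.4 |
| Tuesday's | 4.00 | 9.1 | 51.1 |
| Tuesday's | 8.00 | 25.8 | 16.8 |
| Tuesday's | 10.0 | 37.0 | 6.9 |
| Tuesday's | 15.0 | 52.4 | 2.8 |
| Friday's | 3.00 | 0 | 45.2 |
| Friday's | 6.00 | 2.1 | 26.6 |
| Friday's | 10.0 | 8.4 | 15.7 |
| Friday's | 12.0 | 7.2 | 11.8 |
| Friday's | 15.0 | 11.8 | 7.1 |

(standard deviation of a reading: 1 percentage point)

- at the start none of the gas is in solution

- ranking by amount of product, in percent of the starting material charged, from high to low, at 30 h (alpha / gamma / theta / eta / delta)
- the amount of product, in percent of the starting material charged of the flask you put first, at 30 h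
- the amount of product, in percent of the starting material charged of the flask you put last, at 30 h

Take Tuesday's dilute run and treat the link from remainder to product as a two-way first-order element. Between 4.00 h and 8.00 h, product grows at 0.0859 h⁻¹ per unit of remainder, with [product]/[remainder] at 0.359. Between 10.0 h and 15.0 h, growth is 0.0611 h⁻¹, which is slower, with the ratio at 0.886. A straight line through these two readings reaches zero growth at the stopping ratio, the [product]/[remainder] at which growth ceases (an equilibrium constant), 2.18. Product can therefore hold a share of 68.6% of the pair. The line's slope gives a back constant of 0.0472 h⁻¹, and the pair relaxes at 0.150 h⁻¹.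

Now run Tuesday's flask on from 15.0 h to 30 h in two extreme versions. If the step ran one way, product would reach 87.6%. If balance came at once, it would stand at 66.6%. The slowing growth speaks against the first, so I take the second as the level product approaches, itself an estimate that carries the scatter of the readings. The gap to it closes exponentially, which leaves 65.1%. Friday's larger charge gives less product, so I rank by rising charge and commit to that figure, or slightly below, for delta.

The forecast gave delta > eta > gamma > alpha > theta, 76% for first place, above my figure, and 19% for last, holding that “percent yield falls steadily as the charge rises”.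

The flasks give delta > eta > gamma > alpha > theta, with 65.2% and 19.1%.

    starting material + reagent ⇌ adduct (K = 1700 M⁻¹, k = 0.500 M⁻¹ min⁻¹)
    adduct ⇌ product (K = 2.70, k = 0.00190 min⁻¹)
    gas ⇌ reagent, rate k3*(csat - [reagent]) (kL = 0.00460 min⁻¹)
    2 starting material → homo dimer (k = 0.0160 M⁻¹ min⁻¹)

The remainder is adduct and homo dimer, and product runs back to adduct: without that backward run, delta would hold 86.1% instead of 65.2%. Its relaxation half-life of 4.44 h is short against 30 h. Percentages count each homo dimer as two, so subtract its percentage and the leftover starting material, then apply the share of 68.6%, an estimate from Tuesday's scattered readings. That estimate puts the balance in delta at 62.9% and in theta at 19.2%; left ten times as long, delta holds 67.0% and theta 20.5%.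

(All runs are calculated for an exercise, noise included.)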